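The central quinone ring (C1 and C4 carbonyls, C2 acetoxy, C5 hydroxy, aryl groups para at C3 and C6) is disconnected at C1–C2 into a squarate-derived cyclobutenone (C2–C5) and an α-aryl-β-benzyloxyvinyl unit (C6, C1). Heating the 4-alkenyl-4-silyloxycyclobutenone opens the four-membered ring to a dienylketene whose ketene carbon (C2) closes onto the alkoxy-bearing alkene carbon (C1), delivering the hexasubstituted benzene ring in one operation. The precursor carries benzyl ethers throughout and a triethylsilyl group on its tertiary oxygen, so the para oxygens at C2 and C5 emerge differentiated: the acetate is placed without statistical acylation, and hydrogenolysis with air oxidation finishes the synthesis.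

Key step: step 7

Remark on the chemistry: every oxygen that must end as OH or C=O is carried as a benzyl ether, so dibenzyl squarate 2 and Wittig salt 10 are each made in one step; enol ether 13 is used as an E/Z mixture, and 18 and 20 are racemic.

Step 1
Reactants: 1 squaric acid (3,4-dihydroxycyclobut-3-ene-1,2-dione)
Product: 2 3,4-bis(benzyloxy)cyclobut-3-ene-1,2-dione (dibenzyl squarate)
Conditions: BnOH (excess), toluene, reflux, Dean–Stark
Reagents that add atoms: benzyl alcohol, OCc1ccccc1
Why: Squaric acid is a strong vinylogous diacid that catalyses its own esterification when water is removed azeotropically, the standard way to dialkyl squarates; no stereocentre is formed.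

Step 2
Reactants: 3 1-(benzyloxy)-4-bromobenzene; 2 dibenzyl squarate
Product: 7 3-(benzyloxy)-4-[4-(benzyloxy)phenyl]cyclobut-3-ene-1,2-dione, via aryllithium 4 (not isolated), via lithium alkoxide 5 (not isolated), via trifluoroacetate ester 6 (not isolated)
Conditions: n-BuLi, THF, −78 °C; then 2, −78 °C; then (CF3CO)2O, −78 °C → rt; aq. NaHCO3
Reagents that add atoms: none
Why: Bromine–lithium exchange gives the aryllithium, which adds once (1,2-addition) to a squarate carbonyl at low temperature, and O-trifluoroacetylation of the carbinol triggers the usual squarate-adduct rearrangement with loss of one benzyloxy group to the 3-alkoxy-4-arylcyclobutenedione; the transient stereocentre is destroyed.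

Step 3
Reactants: 8 benzyl chloromethyl ether; 9 triphenylphosphine
Product: 10 (benzyloxymethyl)triphenylphosphonium chloride
Conditions: toluene, rt → 60 °C
Reagents that add atoms: none
Why: SN2 quaternisation of the phosphine by the reactive α-chloro ether gives the Wittig salt, which should precipitate from toluene.

Step 4
Reactants: 10 (benzyloxymethyl)triphenylphosphonium chloride; 11 4-(benzyloxy)benzaldehyde
Product: 13 1-(benzyloxy)-4-[2-(benzyloxy)ethenyl]benzene (E/Z mixture), via phosphorus ylide 12 (not isolated)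
Conditions: KOtBu, THF, 0 °C; then 11, 0 °C → rt
Reagents that add atoms: none
Why: Wittig olefination with the non-stabilised alkoxymethylidene ylide gives the enol ether, and the mixed alkene geometry does not matter because the next step passes through an sp3 dibromide.

Step 5
Reactants: 13 1-(benzyloxy)-4-[2-(benzyloxy)ethenyl]benzene
Product: 15 (Z)-1-(benzyloxy)-4-[2-(benzyloxy)-1-bromoethenyl]benzene, via dibromide 14 (not isolated)
Conditions: Br2 (1 equiv), CH2Cl2, −78 °C; then DBU, −78 °C → rt
Reagents that add atoms: bromine, BrBr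
Why: Electrophilic bromination of the enol ether followed by dehydrobromination (E1-type loss of the acetal bromide, then of the benzylic proton) is the standard addition–elimination route to β-bromo enol ethers; the isomer with bromine cis to the benzyloxy group and the aryl group trans to it is expected to dominate and is the one carried on after chromatography.

Step 6
Reactants: 15 (Z)-1-(benzyloxy)-4-[2-(benzyloxy)-1-bromoethenyl]benzene; 7 3-(benzyloxy)-4-[4-(benzyloxy)phenyl]cyclobut-3-ene-1,2-dione
Product: 18 racemic 3-(benzyloxy)-4-{(Z)-2-(benzyloxy)-1-[4-(benzyloxy)phenyl]ethenyl}-2-[4-(benzyloxy)phenyl]-4-[(triethylsilyl)oxy]cyclobut-2-en-1-one, via vinyllithium 16 (not isolated), via lithium alkoxide 17 (not isolated)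
Conditions: t-BuLi (2 equiv), Et2O, −78 °C; then 7 in THF, −78 °C; then Et3SiOTf, −78 → 0 °C
Reagents that add atoms: triethylsilyl trifluoromethanesulfonate, CC[Si](CC)(CC)OS(=O)(=O)C(F)(F)F
Why: Bromine–lithium exchange with retention gives a vinyllithium held by internal O–Li coordination (lithium cis to OBn, so anti β-elimination is geometrically excluded), which undergoes 1,2-addition at the ketone-like carbonyl next to the benzyloxy-bearing carbon and not at the vinylogous ester carbonyl, and the tertiary alkoxide is O-silylated in situ; the new quaternary stereocentre forms without control (racemic) and is erased in step 7.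

Step 7
Reactants: 18 racemic 3-(benzyloxy)-4-{(Z)-2-(benzyloxy)-1-[4-(benzyloxy)phenyl]ethenyl}-2-[4-(benzyloxy)phenyl]-4-[(triethylsilyl)oxy]cyclobut-2-en-1-one
Product: 21 2,5-bis(benzyloxy)-3,6-bis[4-(benzyloxy)phenyl]-4-[(triethylsilyl)oxy]phenol, via dienylketene 19 (not isolated), via cyclohexadienone 20 (not isolated)
Conditions: toluene, 110 °C, argon
Reagents that add atoms: none
Why: Thermal conrotatory 4π ring opening cleaves the C1–C4 bond of the cyclobutenone (quinone C2···C5) to give dienylketene 19, a disrotatory 6π electrocyclisation joins the ketene carbon to the benzyloxy-bearing alkene terminus (quinone C2–C1), and enolisation of dienone 20 aromatises the ring to phenol 21. The closest known reaction type is the Moore ring expansion of 4-alkenyl-4-oxy-substituted cyclobutenones to hydroquinones and their mono-ethers. The one ring formed, the central six-membered carbocycle, is closed by this 6π electrocyclisation of the ketene–diene and not by an ionic cyclisation. No stereocentre is created: the racemic C4 centre of 18 is lost on ring opening and the transient C6 centre of 20 on enolisation. The step needs torquoselectivity (oxygen outward, alkenyl inward), which the lone-pair donor triethylsilyloxy group at C4 secures, while the para arrangement of the aryl groups was already fixed by the carbonyl-selective addition in step 6. Because the silyl group stays on the oxygen of the former carbinol carbon, only the oxygen of the former ketene carbon appears as a free phenol, and this directs the acetate in step 8.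

Step 8
Reactants: 21 2,5-bis(benzyloxy)-3,6-bis[4-(benzyloxy)phenyl]-4-[(triethylsilyl)oxy]phenol
Product: 23 2,5-bis(benzyloxy)-3,6-bis[4-(benzyloxy)phenyl]-4-hydroxyphenyl acetate, via silyl ether acetate 22 (not isolated)
Conditions: Ac2O, pyridine, DMAP (cat.), CH2Cl2, rt; evaporate; then Et3N·3HF, THF, rt
Reagents that add atoms: acetic anhydride, CC(=O)OC(C)=O
Why: DMAP-catalysed acyl transfer esterifies the only free phenol, and fluoride-mediated desilylation then frees the para oxygen without touching aryl acetate or benzyl ethers; no stereocentre is involved.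

Step 9
Reactants: 23 2,5-bis(benzyloxy)-3,6-bis[4-(benzyloxy)phenyl]-4-hydroxyphenyl acetate
Product: 25 4-hydroxy-2,5-bis(4-hydroxyphenyl)-3,6-dioxocyclohexa-1,4-dien-1-yl acetate (the target), via leuco monoacetate 24 (not isolated)
Conditions: H2 (1 atm), Pd/C, THF–EtOAc, rt; filter under argon; then air, rt
Reagents that add atoms: none
Why: Catalytic hydrogenolysis should cleave all four benzyl ethers while leaving the aryl acetate, and the electron-rich hydroxyhydroquinone then autoxidises across its free para pair of hydroxyls (quinone C1/C4); since the four ring oxygens of the leuco compound are symmetry-equivalent, any acetyl migration before oxidation leads to the same quinone.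

Compound list
1 | squaric acid (3,4-dihydroxycyclobut-3-ene-1,2-dione) | OC1=C(O)C(=O)C1=O | starting material
2 | 3,4-bis(benzyloxy)cyclobut-3-ene-1,2-dione (dibenzyl squarate) | O=C1C(=O)C(OCc2ccccc2)=C1OCc1ccccc1 | intermediate
3 | 1-(benzyloxy)-4-bromobenzene | Brc1ccc(OCc2ccccc2)cc1 | starting material
4 | [4-(benzyloxy)phenyl]lithium (formed in situ) | [Li]c1ccc(OCc2ccccc2)cc1 | intermediate
5 | lithium alkoxide of racemic 2,3-bis(benzyloxy)-4-[4-(benzyloxy)phenyl]-4-hydroxycyclobut-2-en-1-one (formed in situ) | [Li]OC1(c2ccc(OCc3ccccc3)cc2)C(OCc2ccccc2)=C(OCc2ccccc2)C1=O | intermediate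
6 | racemic 2,3-bis(benzyloxy)-1-[4-(benzyloxy)phenyl]-4-oxocyclobut-2-en-1-yl trifluoroacetate (formed in situ) | O=C(OC1(c2ccc(OCc3ccccc3)cc2)C(OCc2ccccc2)=C(OCc2ccccc2)C1=O)C(F)(F)F | intermediate
7 | 3-(benzyloxy)-4-[4-(benzyloxy)phenyl]cyclobut-3-ene-1,2-dione | O=C1C(=O)C(c2ccc(OCc3ccccc3)cc2)=C1OCc1ccccc1 | intermediate
8 | benzyl chloromethyl ether | ClCOCc1ccccc1 | starting material
9 | triphenylphosphine | c1ccc(cc1)P(c1ccccc1)c1ccccc1 | starting material
10 | (benzyloxymethyl)triphenylphosphonium chloride | [Cl-].c1ccc(cc1)[P+](COCc1ccccc1)(c1ccccc1)c1ccccc1 | intermediate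
11 | 4-(benzyloxy)benzaldehyde | O=Cc1ccc(OCc2ccccc2)cc1 | starting material
12 | (benzyloxymethylidene)triphenylphosphorane (formed in situ) | c1ccc(cc1)P(=COCc1ccccc1)(c1ccccc1)c1ccccc1 | intermediate
13 | 1-(benzyloxy)-4-[2-(benzyloxy)ethenyl]benzene, E/Z mixture | C(=COCc1ccccc1)c1ccc(OCc2ccccc2)cc1 | intermediate
14 | 1-(benzyloxy)-4-[2-(benzyloxy)-1,2-dibromoethyl]benzene, diastereomer mixture (formed in situ) | BrC(OCc1ccccc1)C(Br)c1ccc(OCc2ccccc2)cc1 | intermediate
15 | (Z)-1-(benzyloxy)-4-[2-(benzyloxy)-1-bromoethenyl]benzene (Br cis to OBn) | Br/C(=C\OCc1ccccc1)c1ccc(OCc2ccccc2)cc1 | intermediate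
16 | {2-(benzyloxy)-1-[4-(benzyloxy)phenyl]ethenyl}lithium, Li cis to OBn (same geometry as 15; formed in situ) | [Li]/C(=C\OCc1ccccc1)c1ccc(OCc2ccccc2)cc1 | intermediate
17 | lithium alkoxide of racemic 3-(benzyloxy)-4-{(Z)-2-(benzyloxy)-1-[4-(benzyloxy)phenyl]ethenyl}-2-[4-(benzyloxy)phenyl]-4-hydroxycyclobut-2-en-1-one (formed in situ) | [Li]OC1(/C(=C\OCc2ccccc2)c2ccc(OCc3ccccc3)cc2)C(OCc2ccccc2)=C(c2ccc(OCc3ccccc3)cc2)C1=O | intermediate
18 | racemic 3-(benzyloxy)-4-{(Z)-2-(benzyloxy)-1-[4-(benzyloxy)phenyl]ethenyl}-2-[4-(benzyloxy)phenyl]-4-[(triethylsilyl)oxy]cyclobut-2-en-1-one | CC[Si](CC)(CC)OC1(/C(=C\OCc2ccccc2)c2ccc(OCc3ccccc3)cc2)C(OCc2ccccc2)=C(c2ccc(OCc3ccccc3)cc2)C1=O | intermediate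
19 | (3Z,5Z)-3,6-bis(benzyloxy)-2,5-bis[4-(benzyloxy)phenyl]-4-[(triethylsilyl)oxy]hexa-1,3,5-trien-1-one (dienylketene, formed in situ) | O=C=C(c1ccc(OCc2ccccc2)cc1)/C(OCc1ccccc1)=C(/O[Si](CC)(CC)CC)\C(c1ccc(OCc2ccccc2)cc1)=C/OCc1ccccc1 | intermediate
20 | racemic 3,6-bis(benzyloxy)-2,5-bis[4-(benzyloxy)phenyl]-4-[(triethylsilyl)oxy]cyclohexa-2,4-dien-1-one (formed in situ) | O=C1C(c2ccc(OCc3ccccc3)cc2)=C(OCc2ccccc2)C(O[Si](CC)(CC)CC)=C(c2ccc(OCc3ccccc3)cc2)C1OCc1ccccc1 | intermediate
21 | 2,5-bis(benzyloxy)-3,6-bis[4-(benzyloxy)phenyl]-4-[(triethylsilyl)oxy]phenol | CC[Si](CC)(CC)Oc1c(OCc2ccccc2)c(-c2ccc(OCc3ccccc3)cc2)c(O)c(OCc2ccccc2)c1-c1ccc(OCc2ccccc2)cc1 | intermediate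
22 | 2,5-bis(benzyloxy)-3,6-bis[4-(benzyloxy)phenyl]-4-[(triethylsilyl)oxy]phenyl acetate (formed in situ) | CC(=O)Oc1c(OCc2ccccc2)c(-c2ccc(OCc3ccccc3)cc2)c(O[Si](CC)(CC)CC)c(OCc2ccccc2)c1-c1ccc(OCc2ccccc2)cc1 | intermediate
23 | 2,5-bis(benzyloxy)-3,6-bis[4-(benzyloxy)phenyl]-4-hydroxyphenyl acetate | CC(=O)Oc1c(OCc2ccccc2)c(-c2ccc(OCc3ccccc3)cc2)c(O)c(OCc2ccccc2)c1-c1ccc(OCc2ccccc2)cc1 | intermediate
24 | 2,4,5-trihydroxy-3,6-bis(4-hydroxyphenyl)phenyl acetate (leuco monoacetate, formed in situ) | CC(=O)Oc1c(O)c(-c2ccc(O)cc2)c(O)c(O)c1-c1ccc(O)cc1 | intermediate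
25 | 4-hydroxy-2,5-bis(4-hydroxyphenyl)-3,6-dioxocyclohexa-1,4-dien-1-yl acetate (CNP0258037.0) | CC(=O)OC1=C(c2ccc(O)cc2)C(=O)C(O)=C(c2ccc(O)cc2)C1=O | target

Total step count: 9. Longest linear sequence: 7 steps (steps 3–9, from benzyl chloromethyl ether); steps 1–2 form the second branch, which joins in step 6.

Steps most likely to fail

Step 6. What may go wrong: the crowded tertiary lithium alkoxide may fragment or be silylated incompletely before it is trapped; loss of lithium benzyloxide from the vinyllithium and attack at the wrong carbonyl are lesser concerns. The fallback replaces in situ silylation by protonation and late desymmetrisation. It sets out from lithium alkoxide 17, which is quenched with aqueous NH4Cl at −78 °C to give the free carbinol, racemic 3-(benzyloxy)-4-{(Z)-2-(benzyloxy)-1-[4-(benzyloxy)phenyl]ethenyl}-2-[4-(benzyloxy)phenyl]-4-hydroxycyclobut-2-en-1-one F1. Heating this in toluene at 110 °C, with the hydroxyl as the outward-rotating donor, should give the centrosymmetric 2,5-bis(benzyloxy)-3,6-bis[4-(benzyloxy)phenyl]benzene-1,4-diol F2. One equivalent of Ac2O with pyridine and DMAP then acetylates one of the two equivalent hydroxyls; the diol is recycled and the diacetate saponified back. The monoacetate is 23, where the route is rejoined.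

Step 5. What may go wrong: HBr may be lost with the wrong geometry (bromine trans to OBn, whose lithio derivative would expel lithium benzyloxide), or bromide may debenzylate the bromo-oxocarbenium ion. The fallback takes the geometry from a chelated enolate instead of an elimination. It sets out from 3: aryllithium 4 is acylated with purchased 2-(benzyloxy)-N-methoxy-N-methylacetamide to give 2-(benzyloxy)-1-[4-(benzyloxy)phenyl]ethan-1-one F3. KN(SiMe3)2 followed by PhNTf2 traps the enolate, whose oxygen lies cis to OBn, as (Z)-2-(benzyloxy)-1-[4-(benzyloxy)phenyl]ethenyl trifluoromethanesulfonate F4. Coupling with Me3SnSnMe3 under Pd(PPh3)4 catalysis with LiCl gives, with retention, (Z)-{2-(benzyloxy)-1-[4-(benzyloxy)phenyl]ethenyl}trimethylstannane F5. MeLi at −78 °C then effects tin–lithium exchange to vinyllithium 16, from which step 6 continues.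

Step 7. What may go wrong: the alkenyl group may rotate outward during ring opening, or the dienylketene may be consumed by other pathways before its ketene carbon reaches the alkene terminus, whose benzyloxy group points into the closing ring. The fallback builds on a preformed quinone ring by cross-coupling. It sets out from 3: lithiation as in step 2, B(OiPr)3 and acidic work-up give [4-(benzyloxy)phenyl]boronic acid F6. Purchased tetrabromo-1,4-benzoquinone and BnONa (2 equiv) give, by double addition–elimination, 2,5-bis(benzyloxy)-3,6-dibromocyclohexa-2,5-diene-1,4-dione F7. A twofold Suzuki–Miyaura coupling of the two (Pd(PPh3)4, K3PO4, dioxane) gives 2,5-bis(benzyloxy)-3,6-bis[4-(benzyloxy)phenyl]cyclohexa-2,5-diene-1,4-dione F8. H2 over Pd/C removes all four benzyl groups and air reoxidises the leuco compound to atromentin, 2,5-dihydroxy-3,6-bis(4-hydroxyphenyl)cyclohexa-2,5-diene-1,4-dione F9. One equivalent of acetyl chloride with NaHCO3 then acylates one of the two acidic enol hydroxyls (statistical, with separation and recycling) and gives 25 directly.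

Further compounds
F1 | step 6 | racemic 3-(benzyloxy)-4-{(Z)-2-(benzyloxy)-1-[4-(benzyloxy)phenyl]ethenyl}-2-[4-(benzyloxy)phenyl]-4-hydroxycyclobut-2-en-1-one | OC1(/C(=C\OCc2ccccc2)c2ccc(OCc3ccccc3)cc2)C(OCc2ccccc2)=C(c2ccc(OCc3ccccc3)cc2)C1=O
F2 | step 6 | 2,5-bis(benzyloxy)-3,6-bis[4-(benzyloxy)phenyl]benzene-1,4-diol | Oc1c(OCc2ccccc2)c(-c2ccc(OCc3ccccc3)cc2)c(O)c(OCc2ccccc2)c1-c1ccc(OCc2ccccc2)cc1
F3 | step 5 | 2-(benzyloxy)-1-[4-(benzyloxy)phenyl]ethan-1-one | O=C(COCc1ccccc1)c1ccc(OCc2ccccc2)cc1
F4 | step 5 | (Z)-2-(benzyloxy)-1-[4-(benzyloxy)phenyl]ethenyl trifluoromethanesulfonate | FC(F)(F)S(=O)(=O)O/C(=C\OCc1ccccc1)c1ccc(OCc2ccccc2)cc1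
F5 | step 5 | (Z)-{2-(benzyloxy)-1-[4-(benzyloxy)phenyl]ethenyl}trimethylstannane | C[Sn](C)(C)/C(=C\OCc1ccccc1)c1ccc(OCc2ccccc2)cc1
F6 | step 7 | [4-(benzyloxy)phenyl]boronic acid | OB(O)c1ccc(OCc2ccccc2)cc1
F7 | step 7 | 2,5-bis(benzyloxy)-3,6-dibromocyclohexa-2,5-diene-1,4-dione | O=C1C(Br)=C(OCc2ccccc2)C(=O)C(Br)=C1OCc1ccccc1
F8 | step 7 | 2,5-bis(benzyloxy)-3,6-bis[4-(benzyloxy)phenyl]cyclohexa-2,5-diene-1,4-dione | O=C1C(c2ccc(OCc3ccccc3)cc2)=C(OCc2ccccc2)C(=O)C(c2ccc(OCc3ccccc3)cc2)=C1OCc1ccccc1
F9 | step 7 | atromentin, 2,5-dihydroxy-3,6-bis(4-hydroxyphenyl)cyclohexa-2,5-diene-1,4-dione | O=C1C(O)=C(c2ccc(O)cc2)C(=O)C(O)=C1c1ccc(O)cc1
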